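**Remark on the chemistry:** the ring is numbered O1, O2, C3 (ketal carbon), C4, C5, C6 (CH carbon) and the compound names keep these locants; aldehyde 10 is assumed to be a catalogue compound (otherwise two routine steps from propane-1,3-diol).

## Analysis of the target

The target 29 is a monocyclic 1,2-dioxane. C3 is a methoxy peroxyketal carbon that also carries the (E)-hexadec-6-en-4-yn-1-yl chain, and C6 is a CH carbon that carries the CH2CO2H arm. The two stereocentres are C3 (R) and C6 (S). The methoxy group and the acetic acid arm are cis, so in the chair both carbon substituents are equatorial and the methoxy group is axial, where it gains the anomeric stabilisation from O2. C3 is therefore the thermodynamically preferred ketal epimer and can be corrected under acid, whereas C6 must be set absolutely. The O–O bond is cleaved by hydrogenation catalysts, phosphines and low-valent metals and is fragmented by base through C6–H. A carbonyl group β to C6 invites ring opening by β-elimination, the ketal is acid-labile, and the conjugated enyne is sensitive to oxidants, diimide and metathesis catalysts. The hard part is to make a configurationally defined secondary C–O–O bond and to carry the peroxide through carbon–carbon bond formation. The route rests on the fact that C4–C5 is the only ring bond that touches neither oxygenated carbon. C3 and C6 can therefore first be tied together through the peroxide, each carrying a vinyl group, and the carbocyclic bond can be closed last as a temporary C4=C5 alkene.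

## Retrosynthetic reasoning

**Carboxyl group, 29 to 27.** The acid is traced back to the primary alcohol 27, so only the oxidation level of the arm changes. A carbonyl group β to C6 would make the displacement that sets C6 impossible (elimination instead of substitution) and would expose the ring to β-elimination in the fluoride and amine steps. The arm is therefore carried as a silyl-protected hydroxyethyl group, and the forward oxidation has to spare the O–O bond, the ketal and the enyne.

**Enyne, 27 to 23 and 26.** The C(sp)–C(sp2) bond of the enyne is cut. This makes the end game convergent, fixes the E geometry in the vinyl iodide 26 (from alkyne 24), and keeps the enyne away from the metathesis and the alkene reduction. The coupling must run at room temperature with a dialkyl peroxide present.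

**Adjustments on the ring, 23 to 20.** Both silicon groups of 22 are removed in one operation to give 23. 22 is the ketal epimer obtained by acid equilibration of the saturated mixture 21. 21 comes from the dihydrodioxine 20 by a hydrogen transfer that does not cleave O–O. No skeletal bond is cut here; the sequence only removes the temporary alkene and corrects C3.

**Ring closure, 20 to 19.** The C4=C5 bond is cut to give the acyclic mixed peroxyketal 19, which has a vinyl group on C3 and one on C6. Any other ring disconnection would require a ring-forming C–O or O–O bond and a preformed stereodefined hydroperoxide on a long chain. The forward step is a ring-closing metathesis that forms no stereocentre and must leave the silyl-capped alkyne alone.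

**C6–O1 bond, 19 to 8 and 16.** The vinyl group on C6 of 19 is traced to the ethynyl group of 18, and the C6–O1 bond of 18 is cut. The oxygen comes from the tertiary hydroperoxy ketal 8 and the carbon from the (S)-propargylic mesylate 16; substitution with inversion sets C6. A propargylic electrophile is chosen over an allylic one because it does not ionise or react with allylic transposition. A photooxygenative ene route to an allylic hydroperoxide was not used, because hydrogen atoms next to a carboxyl group are abstracted preferentially, which places the oxygen on the wrong carbon and in any case gives a racemate.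

**Hydroperoxy ketal, 8 to 1 and 5.** 8 is the adduct of the peroxide O–H bond across the enol ether of allene 7. 7 arises by cutting the bond between the allene carbon and the chain, which gives lithiated methoxyallene (from 5) and iodide 4. 4 comes from chloride 3 and that from 5-chloropent-1-yne 1. The bulky silyl cap is introduced first because it must shield the alkyne in the reduction and metathesis steps.

**Mesylate, 16 to 9 and 10.** 16 comes from alcohol 15, which is the desilylated form of 14. The C–H bond at the carbinol carbon of 14 is traced to an enantioselective transfer hydrogenation of ynone 13. 13 comes from the racemic alcohol 12, whose carbinol–alkyne bond is cut to give alkyne 9 and aldehyde 10.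

**Vinyl iodide, 26 to 24.** The C–I and C–H bonds across the alkene are traced to a syn hydrometallation of the terminal alkyne 24, which fixes the E geometry.

## Alternatives that were turned down

**Alternative 1:** Both C–O bonds (C3–O2 and C6–O1) are disconnected together. In the forward direction singlet oxygen adds across the termini of 1-[(E)-hexadec-6-en-4-yn-1-yl]-2-(tert-butyldimethylsilyloxy)cyclohexa-1,3-diene A2 to give racemic 1-[(E)-hexadec-6-en-4-yn-1-yl]-6-(tert-butyldimethylsilyloxy)-2,3-dioxabicyclo[2.2.2]oct-5-ene A1. The carbon bridge is then cut by unmasking the ketone, Baeyer–Villiger insertion next to the bridgehead, and methanolysis to the methoxy ketal and the acetate arm.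
- For: one step makes the peroxide and both C–O bonds, the bicycle forces the two oxygens onto one face, and no hydroperoxide has to be prepared. In bond economy it is stronger than the chosen route.
- Against: nothing distinguishes the two faces of the diene, so A1 is racemic and a resolution would be needed. Silyl dienol ethers can also react with singlet oxygen by silyl or hydrogen transfer. The peracid of the ring expansion meets the enyne alkene and an α-peroxy ketone whose migrating carbon carries the peroxide.
- Comparison: the chosen route is longer, but it takes the C6 configuration from a catalytic ketone reduction and exposes the enyne to no oxidant stronger than a buffered oxoammonium salt.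

**Alternative 2:** The O2–C3 bond is disconnected. In the forward direction acid ionises the dimethyl ketal of (3S,12E)-1-[(tert-butyldiphenylsilyl)oxy]-3-hydroperoxy-6,6-dimethoxydocos-12-en-10-yne A4, and the hydroperoxide captures the oxocarbenium ion to give tert-butyl{2-[(3R,6S)-3-[(E)-hexadec-6-en-4-yn-1-yl]-3-methoxy-1,2-dioxan-6-yl]ethoxy}diphenylsilane A3.
- For: the ring closes under thermodynamic control, so the ring and the C3 epimer are settled in one step; no transition metal meets the peroxide; and no temporary double bond has to be removed. On these three points it is stronger than the chosen route.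
- Against: it needs the free, enantiopure secondary hydroperoxide A4. This can only come from displacement at an unactivated secondary carbon between two methylene groups, where substitution is slow and elimination competes. A4 must then be carried beside an acid-labile ketal, and the sequence is linear.
- Comparison: the chosen route makes the C6–O bond at an activated propargylic carbon with a non-enolisable ketal hydroperoxide and joins two fragments of similar size. It pays with the question of ruthenium–peroxide compatibility and two extra steps after ring closure.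

**Alternative 3:** The O1–C6 bond and the CH2–CO2Me bond are disconnected in one operation. In the forward direction a chiral divalent-palladium catalyst under carbon monoxide in methanol lets the terminal oxygen of (6-hydroperoxy-6-methoxydec-9-en-1-yn-1-yl)trimethylsilane A6 add to the coordinated alkene in a 6-exo closure. CO insertion and methanolysis then give methyl 2-[(3R,6S)-3-methoxy-3-[5-(trimethylsilyl)pent-4-yn-1-yl]-1,2-dioxan-6-yl]acetate A5.
- For: ring, C6 stereocentre and ester are made in one step from a simple hydroperoxide, with no sulfonate displacement and no late oxidation. In step count it is clearly stronger.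
- Against: ligand control of the alkene face in a peroxypalladation is not established. Hydroperoxides oxidise phosphine-type ligands and are decomposed by palladium hydride or zerovalent palladium formed in the cycle. A6 is racemic at C3, so matched and mismatched pairs arise, and β-hydride elimination competes with CO insertion.
- Comparison: the chosen route takes its stereocontrol from a ketone transfer hydrogenation and an inverting substitution, and its key step creates no stereocentre, so its risk is limited to catalyst turnover.

Key step: step 12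

## Route

Step 1
Reactants: 1 5-chloropent-1-yne
Product: 3 (5-chloropent-1-yn-1-yl)tri(propan-2-yl)silane, via lithium 5-chloropent-1-yn-1-ide 2 (not isolated)
Conditions: n-BuLi, THF, −78 °C; then i-Pr3SiOTf, −78 °C to rt
Reagents that add atoms: triisopropylsilyl trifluoromethanesulfonate, CC(C)[Si](OS(=O)(=O)C(F)(F)F)(C(C)C)C(C)C
Why: Deprotonation of the terminal alkyne and C-silylation of the acetylide; the primary chloride is inert at low temperature. The bulky cap later shields the alkyne from hydrogenation, diimide and the ruthenium carbene.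

Step 2
Reactants: 3 (5-chloropent-1-yn-1-yl)tri(propan-2-yl)silane
Product: 4 (5-iodopent-1-yn-1-yl)tri(propan-2-yl)silane
Conditions: NaI, acetone, reflux
Reagents that add atoms: sodium iodide, [Na+].[I-]
Why: Finkelstein halide exchange, driven by precipitation of NaCl, gives the iodide needed for a clean alkylation in step 3.

Step 3
Reactants: 5 methoxyallene (1-methoxypropa-1,2-diene); 4 (5-iodopent-1-yn-1-yl)tri(propan-2-yl)silane
Product: 7 (6-methoxyocta-6,7-dien-1-yn-1-yl)tri(propan-2-yl)silane, via 1-lithio-1-methoxypropa-1,2-diene 6 (not isolated)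
Conditions: n-BuLi, THF, −40 °C; then 4, −78 °C to rt
Reagents that add atoms: none
Why: Lithiation of the alkoxyallene at the oxygen-bearing carbon and SN2 alkylation with a primary iodide, the standard route to 1-alkyl-1-alkoxyallenes. The product is an enol ether and is handled without contact with acid.

Step 4
Reactants: 7 (6-methoxyocta-6,7-dien-1-yn-1-yl)tri(propan-2-yl)silane
Product: 8 (6-hydroperoxy-6-methoxyoct-7-en-1-yn-1-yl)tri(propan-2-yl)silane (racemic)
Conditions: H2O2 (anhydrous, in Et2O, large excess), PPTS (cat.), 0 °C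
Reagents that add atoms: hydrogen peroxide, OO
Why: Acid-catalysed addition of an O–H bond across an enol ether: protonation at the central allene carbon gives the methoxy-stabilised allyl cation, which is captured at the oxygen-bearing carbon, as when alcohols add to alkoxyallenes to give acrolein-type ketals. The excess of H2O2 suppresses the bis-peroxide; the configuration at this carbon does not matter because it is equilibrated in step 14.

Step 5
Reactants: 9 ethynyltrimethylsilane; 10 3-[(tert-butyldiphenylsilyl)oxy]propanal
Product: 12 rac-5-[(tert-butyldiphenylsilyl)oxy]-1-(trimethylsilyl)pent-1-yn-3-ol, via lithium (trimethylsilyl)acetylide 11 (not isolated)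
Conditions: n-BuLi, THF, −78 °C; then 10, −78 to 0 °C
Reagents that add atoms: none
Why: 1,2-Addition of a lithium acetylide to an aldehyde; the low temperature avoids β-elimination of the silyloxy group.

Step 6
Reactants: 12 rac-5-[(tert-butyldiphenylsilyl)oxy]-1-(trimethylsilyl)pent-1-yn-3-ol
Product: 13 5-[(tert-butyldiphenylsilyl)oxy]-1-(trimethylsilyl)pent-1-yn-3-one
Conditions: Dess–Martin periodinane, NaHCO3, CH2Cl2, rt
Reagents that add atoms: none
Why: Dess–Martin oxidation of a propargylic alcohol to the ynone under buffered, non-basic conditions that leave both silyl groups in place.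

Step 7
Reactants: 13 5-[(tert-butyldiphenylsilyl)oxy]-1-(trimethylsilyl)pent-1-yn-3-one
Product: 14 (3S)-5-[(tert-butyldiphenylsilyl)oxy]-1-(trimethylsilyl)pent-1-yn-3-ol
Conditions: Ru[(S,S)-TsDPEN](p-cymene) (preformed amido complex, 1 mol%), i-PrOH, rt
Reagents that add atoms: none
Why: Noyori asymmetric transfer hydrogenation of an alkyl alkynyl ketone. The (S,S) catalyst distinguishes the alkynyl from the alkyl substituent and should give the (S) carbinol, as it does with other ynones; base-free conditions avoid conjugate addition and β-elimination.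

Step 8
Reactants: 14 (3S)-5-[(tert-butyldiphenylsilyl)oxy]-1-(trimethylsilyl)pent-1-yn-3-ol
Product: 15 (3S)-5-[(tert-butyldiphenylsilyl)oxy]pent-1-yn-3-ol
Conditions: K2CO3, MeOH, rt
Reagents that add atoms: none
Why: Methoxide-induced protodesilylation of the C(sp)–SiMe3 bond; the silyl ether and the stereocentre are not affected.

Step 9
Reactants: 15 (3S)-5-[(tert-butyldiphenylsilyl)oxy]pent-1-yn-3-ol
Product: 16 (3S)-5-[(tert-butyldiphenylsilyl)oxy]pent-1-yn-3-yl methanesulfonate
Conditions: MsCl, Et3N, CH2Cl2, −20 °C
Reagents that add atoms: methanesulfonyl chloride, CS(=O)(=O)Cl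
Why: Sulfonylation of the secondary alcohol with retention at carbon. A propargylic mesylate does not ionise readily and is used without storage.

Step 10
Reactants: 8 (6-hydroperoxy-6-methoxyoct-7-en-1-yn-1-yl)tri(propan-2-yl)silane; 16 (3S)-5-[(tert-butyldiphenylsilyl)oxy]pent-1-yn-3-yl methanesulfonate
Product: 18 (3R)-5-[(tert-butyldiphenylsilyl)oxy]pent-1-yn-3-yl 3-methoxy-8-[tri(propan-2-yl)silyl]oct-1-en-7-yn-3-yl peroxide (both epimers at the ketal carbon), via cesium 3-methoxy-8-[tri(propan-2-yl)silyl]oct-1-en-7-yn-3-yl peroxide 17 (not isolated)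
Conditions: CsOH·H2O, DMF, 0 °C; then 16, 0 °C to rt
Reagents that add atoms: none
Why: SN2 alkylation of the cesium salt of an α-alkoxy hydroperoxide by a secondary sulfonate. The peroxide anion is a strong α-effect nucleophile but a weak base, and the propargylic carbon is activated towards direct substitution. Inversion converts the (S) mesylate into the (R) peroxide and so sets C6.

Step 11
Reactants: 18 (3R)-5-[(tert-butyldiphenylsilyl)oxy]pent-1-yn-3-yl 3-methoxy-8-[tri(propan-2-yl)silyl]oct-1-en-7-yn-3-yl peroxide
Product: 19 (3R)-5-[(tert-butyldiphenylsilyl)oxy]pent-1-en-3-yl 3-methoxy-8-[tri(propan-2-yl)silyl]oct-1-en-7-yn-3-yl peroxide (both epimers at the ketal carbon)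
Conditions: H2 (1 atm), Pd/CaCO3 poisoned with Pb(OAc)2 (Lindlar catalyst), quinoline, EtOAc, 0 °C, stopped after one equivalent
Reagents that add atoms: none
Why: Lindlar semi-hydrogenation: the terminal alkyne binds to the poisoned palladium surface in preference to the alkene and to the hindered silyl alkyne. The poisoned catalyst at low temperature should be slow in O–O hydrogenolysis.

Step 12
Reactants: 19 (3R)-5-[(tert-butyldiphenylsilyl)oxy]pent-1-en-3-yl 3-methoxy-8-[tri(propan-2-yl)silyl]oct-1-en-7-yn-3-yl peroxide
Product: 20 (6R)-6-{2-[(tert-butyldiphenylsilyl)oxy]ethyl}-3-methoxy-3-{5-[tri(propan-2-yl)silyl]pent-4-yn-1-yl}-3,6-dihydro-1,2-dioxine (both epimers at C3)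
Conditions: RuCl2(=CHPh)(PCy3)(H2IMes) (second-generation Grubbs catalyst, 10 mol%), CH2Cl2 (0.005 M), 40 °C, argon purge
Reagents that add atoms: none
Why: Ring-closing metathesis: the ruthenium carbene should load on the less hindered vinyl group at C6 by [2+2] cycloaddition and cycloreversion, and the new alkylidene then engages the vinyl group on the ketal carbon through a second ruthenacyclobutane, releasing ethene. The closest known reactions are ring-closing metatheses of dialkenyl peroxides and of acrolein-type mixed acetals to unsaturated six-membered oxygen heterocycles. The substrate is a 4,5-dioxaocta-1,7-diene, so the closure gives a six-membered ring with an endocyclic cis C4=C5 bond (not a five-membered ring, which would need a 1,6-diene). No stereocentre is formed: C6 is untouched and keeps the configuration set in step 10, and both C3 epimers should cyclise. The step needs diene-over-enyne chemoselectivity, which the triisopropylsilyl cap on the alkyne provides, and it needs the dialkyl peroxide to survive, which high dilution, short heating and removal of ethene are meant to ensure.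

Step 13
Reactants: 20 (6R)-6-{2-[(tert-butyldiphenylsilyl)oxy]ethyl}-3-methoxy-3-{5-[tri(propan-2-yl)silyl]pent-4-yn-1-yl}-3,6-dihydro-1,2-dioxine
Product: 21 (6S)-6-{2-[(tert-butyldiphenylsilyl)oxy]ethyl}-3-methoxy-3-{5-[tri(propan-2-yl)silyl]pent-4-yn-1-yl}-1,2-dioxane (both epimers at C3)
Conditions: KO2CN=NCO2K, AcOH, CH2Cl2, 0 °C to rt
Reagents that add atoms: none
Why: Diimide reduction: concerted syn transfer of H2 to the cis ring alkene without contact between the O–O bond and a metal, the usual way to saturate unsaturated cyclic peroxides; the bulky silyl alkyne should react much more slowly. The spatial arrangement at C6 is unchanged; the descriptor becomes S only because C5 is now CH2.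

Step 14
Reactants: 21 (6S)-6-{2-[(tert-butyldiphenylsilyl)oxy]ethyl}-3-methoxy-3-{5-[tri(propan-2-yl)silyl]pent-4-yn-1-yl}-1,2-dioxane
Product: 22 (3R,6S)-6-{2-[(tert-butyldiphenylsilyl)oxy]ethyl}-3-methoxy-3-{5-[tri(propan-2-yl)silyl]pent-4-yn-1-yl}-1,2-dioxane
Conditions: PPTS (cat.), MeOH–CH2Cl2, rt
Reagents that add atoms: methanol, CO
Why: Acid-catalysed ketal exchange through the cyclic peroxycarbenium ion puts C3 under thermodynamic control. The favoured chair has the methoxy group axial (anomeric effect) and both carbon substituents equatorial, which is the (3R,6S) isomer; the minor epimer can be separated and resubmitted.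

Step 15
Reactants: 22 (3R,6S)-6-{2-[(tert-butyldiphenylsilyl)oxy]ethyl}-3-methoxy-3-{5-[tri(propan-2-yl)silyl]pent-4-yn-1-yl}-1,2-dioxane
Product: 23 2-[(3R,6S)-3-methoxy-3-(pent-4-yn-1-yl)-1,2-dioxan-6-yl]ethan-1-ol
Conditions: Bu4NF, THF, 0 °C to rt
Reagents that add atoms: none
Why: Fluoride cleaves both the Si–C(sp) and the Si–O bond in one operation. No carbonyl group is β to C6 at this stage, so the basic fluoride has no pathway for ring opening.

Step 16
Reactants: 24 undec-1-yne
Product: 26 (E)-1-iodoundec-1-ene, via chlorobis(cyclopentadienyl)[(E)-undec-1-en-1-yl]zirconium 25 (not isolated)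
Conditions: Cp2Zr(H)Cl, CH2Cl2, rt; then I2, 0 °C
Reagents that add atoms: iodine, II
Why: Hydrozirconation adds Zr–H syn with zirconium at the terminal carbon, and iodinolysis proceeds with retention, so the E iodide is expected.

Step 17
Reactants: 23 2-[(3R,6S)-3-methoxy-3-(pent-4-yn-1-yl)-1,2-dioxan-6-yl]ethan-1-ol; 26 (E)-1-iodoundec-1-ene
Product: 27 2-[(3R,6S)-3-[(E)-hexadec-6-en-4-yn-1-yl]-3-methoxy-1,2-dioxan-6-yl]ethan-1-ol
Conditions: Pd(PPh3)4 (5 mol%), CuI (10 mol%), i-Pr2NH, THF, rt
Reagents that add atoms: none
Why: Sonogashira coupling of a terminal alkyne with a vinyl iodide, with retention of the alkene geometry. The conditions are mild enough for hindered dialkyl peroxides and ketals, and the free hydroxyl group does not interfere.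

Step 18
Reactants: 27 2-[(3R,6S)-3-[(E)-hexadec-6-en-4-yn-1-yl]-3-methoxy-1,2-dioxan-6-yl]ethan-1-ol
Product: 29 2-[(3R,6S)-3-[(E)-hexadec-6-en-4-yn-1-yl]-3-methoxy-1,2-dioxan-6-yl]acetic acid (target), via 2-[(3R,6S)-3-[(E)-hexadec-6-en-4-yn-1-yl]-3-methoxy-1,2-dioxan-6-yl]acetaldehyde 28 (not isolated)
Conditions: TEMPO (cat.), PhI(OAc)2, MeCN–pH 7 phosphate buffer, 0 °C to rt
Reagents that add atoms: water, O
Why: Oxoammonium-mediated oxidation of the primary alcohol to the aldehyde and, through its hydrate, to the acid. The buffered, non-basic medium should spare the ketal, the O–O bond and the enyne, and the β-peroxy aldehyde is oxidised further before it can eliminate.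

## Compound list

1 | 5-chloropent-1-yne | C#CCCCCl | starting material
2 | lithium 5-chloropent-1-yn-1-ide | [Li]C#CCCCCl | intermediate
3 | (5-chloropent-1-yn-1-yl)tri(propan-2-yl)silane | CC(C)[Si](C(C)C)(C(C)C)C#CCCCCl | intermediate
4 | (5-iodopent-1-yn-1-yl)tri(propan-2-yl)silane | CC(C)[Si](C(C)C)(C(C)C)C#CCCCI | intermediate
5 | methoxyallene (1-methoxypropa-1,2-diene) | COC=C=C | starting material
6 | 1-lithio-1-methoxypropa-1,2-diene | COC([Li])=C=C | intermediate
7 | (6-methoxyocta-6,7-dien-1-yn-1-yl)tri(propan-2-yl)silane | COC(CCCC#C[Si](C(C)C)(C(C)C)C(C)C)=C=C | intermediate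
8 | (6-hydroperoxy-6-methoxyoct-7-en-1-yn-1-yl)tri(propan-2-yl)silane, racemic | COC(OO)(C=C)CCCC#C[Si](C(C)C)(C(C)C)C(C)C | intermediate
9 | ethynyltrimethylsilane | C#C[Si](C)(C)C | starting material
10 | 3-[(tert-butyldiphenylsilyl)oxy]propanal | O=CCCO[Si](c1ccccc1)(c1ccccc1)C(C)(C)C | starting material
11 | lithium (trimethylsilyl)acetylide | [Li]C#C[Si](C)(C)C | intermediate
12 | rac-5-[(tert-butyldiphenylsilyl)oxy]-1-(trimethylsilyl)pent-1-yn-3-ol | C[Si](C)(C)C#CC(O)CCO[Si](c1ccccc1)(c1ccccc1)C(C)(C)C | intermediate
13 | 5-[(tert-butyldiphenylsilyl)oxy]-1-(trimethylsilyl)pent-1-yn-3-one | C[Si](C)(C)C#CC(=O)CCO[Si](c1ccccc1)(c1ccccc1)C(C)(C)C | intermediate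
14 | (3S)-5-[(tert-butyldiphenylsilyl)oxy]-1-(trimethylsilyl)pent-1-yn-3-ol | C[Si](C)(C)C#C[C@@H](O)CCO[Si](c1ccccc1)(c1ccccc1)C(C)(C)C | intermediate
15 | (3S)-5-[(tert-butyldiphenylsilyl)oxy]pent-1-yn-3-ol | C#C[C@@H](O)CCO[Si](c1ccccc1)(c1ccccc1)C(C)(C)C | intermediate
16 | (3S)-5-[(tert-butyldiphenylsilyl)oxy]pent-1-yn-3-yl methanesulfonate | C#C[C@@H](OS(C)(=O)=O)CCO[Si](c1ccccc1)(c1ccccc1)C(C)(C)C | intermediate
17 | cesium 3-methoxy-8-[tri(propan-2-yl)silyl]oct-1-en-7-yn-3-yl peroxide | COC(O[O-])(C=C)CCCC#C[Si](C(C)C)(C(C)C)C(C)C.[Cs+] | intermediate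
18 | (3R)-5-[(tert-butyldiphenylsilyl)oxy]pent-1-yn-3-yl 3-methoxy-8-[tri(propan-2-yl)silyl]oct-1-en-7-yn-3-yl peroxide, both epimers at the ketal carbon | CC(C)[Si](C(C)C)(C(C)C)C#CCCCC(OC)(C=C)OO[C@@H](C#C)CCO[Si](c1ccccc1)(c1ccccc1)C(C)(C)C | intermediate
19 | (3R)-5-[(tert-butyldiphenylsilyl)oxy]pent-1-en-3-yl 3-methoxy-8-[tri(propan-2-yl)silyl]oct-1-en-7-yn-3-yl peroxide, both epimers at the ketal carbon | CC(C)[Si](C(C)C)(C(C)C)C#CCCCC(OC)(C=C)OO[C@@H](C=C)CCO[Si](c1ccccc1)(c1ccccc1)C(C)(C)C | intermediate
20 | (6R)-6-{2-[(tert-butyldiphenylsilyl)oxy]ethyl}-3-methoxy-3-{5-[tri(propan-2-yl)silyl]pent-4-yn-1-yl}-3,6-dihydro-1,2-dioxine, both epimers at C3 | CC(C)[Si](C(C)C)(C(C)C)C#CCCCC1(OC)C=C[C@@H](CCO[Si](c2ccccc2)(c2ccccc2)C(C)(C)C)OO1 | intermediate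
21 | (6S)-6-{2-[(tert-butyldiphenylsilyl)oxy]ethyl}-3-methoxy-3-{5-[tri(propan-2-yl)silyl]pent-4-yn-1-yl}-1,2-dioxane, both epimers at C3 | CC(C)[Si](C(C)C)(C(C)C)C#CCCCC1(OC)CC[C@@H](CCO[Si](c2ccccc2)(c2ccccc2)C(C)(C)C)OO1 | intermediate
22 | (3R,6S)-6-{2-[(tert-butyldiphenylsilyl)oxy]ethyl}-3-methoxy-3-{5-[tri(propan-2-yl)silyl]pent-4-yn-1-yl}-1,2-dioxane | CC(C)[Si](C(C)C)(C(C)C)C#CCCC[C@]1(OC)CC[C@@H](CCO[Si](c2ccccc2)(c2ccccc2)C(C)(C)C)OO1 | intermediate
23 | 2-[(3R,6S)-3-methoxy-3-(pent-4-yn-1-yl)-1,2-dioxan-6-yl]ethan-1-ol | C#CCCC[C@]1(OC)CC[C@@H](CCO)OO1 | intermediate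
24 | undec-1-yne | C#CCCCCCCCCC | starting material
25 | chlorobis(cyclopentadienyl)[(E)-undec-1-en-1-yl]zirconium | CCCCCCCCC/C=C/[Zr](Cl)(C1C=CC=C1)C1C=CC=C1 | intermediate
26 | (E)-1-iodoundec-1-ene | CCCCCCCCC/C=C/I | intermediate
27 | 2-[(3R,6S)-3-[(E)-hexadec-6-en-4-yn-1-yl]-3-methoxy-1,2-dioxan-6-yl]ethan-1-ol | CCCCCCCCC/C=C/C#CCCC[C@]1(OC)CC[C@@H](CCO)OO1 | intermediate
28 | 2-[(3R,6S)-3-[(E)-hexadec-6-en-4-yn-1-yl]-3-methoxy-1,2-dioxan-6-yl]acetaldehyde | CCCCCCCCC/C=C/C#CCCC[C@]1(OC)CC[C@@H](CC=O)OO1 | intermediate
29 | 2-[(3R,6S)-3-[(E)-hexadec-6-en-4-yn-1-yl]-3-methoxy-1,2-dioxan-6-yl]acetic acid | CCCCCCCCC/C=C/C#CCCC[C@]1(OC)CC[C@@H](CC(=O)O)OO1 | target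

## Step count and least certain steps

Total: 18 steps. Longest linear sequence: 13 steps (steps 5 to 15, then 17 and 18).

**Step 12 (key step).** The ruthenium carbene may engage the vinyl group on the fully substituted ketal carbon only slowly. During the long reaction time the catalyst can be degraded by the peroxide (oxidation of released phosphine), or the bis-allylic peroxide can be isomerised by ruthenium, so the closure stalls or the product is lost.

Fallback: the ring is closed at the O1–C6 bond by intramolecular alkylation, which needs no alkene. It sets out from 15 and 4 and returns at 21.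
- The dianion of 15 (n-BuLi, two equivalents) is carboxylated with CO2 to (S)-6-[(tert-butyldiphenylsilyl)oxy]-4-hydroxyhex-2-ynoic acid F1.
- Hydrogenation over Rh/Al2O3 and acid-catalysed lactonisation give (R)-5-{2-[(tert-butyldiphenylsilyl)oxy]ethyl}oxolan-2-one F2.
- Iodine–lithium exchange on 4 with t-BuLi gives {5-[tri(propan-2-yl)silyl]pent-4-yn-1-yl}lithium F3, which adds once to F2 at −78 °C to give (R)-1-[(tert-butyldiphenylsilyl)oxy]-3-hydroxy-11-[tri(propan-2-yl)silyl]undec-10-yn-6-one F4.
- Mesylation gives (R)-1-[(tert-butyldiphenylsilyl)oxy]-6-oxo-11-[tri(propan-2-yl)silyl]undec-10-yn-3-yl methanesulfonate F5.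
- H2O2 in methanol with catalytic acid converts the ketone into (3R)-1-[(tert-butyldiphenylsilyl)oxy]-6-hydroperoxy-6-methoxy-11-[tri(propan-2-yl)silyl]undec-10-yn-3-yl methanesulfonate F6.
- KOtBu with 18-crown-6 closes the ring in a 6-exo-tet substitution with inversion to give 21.

The same carbinol carbon of 15 is inverted as in the main route, so the C6 configuration is the same.

**Step 10.** The tertiary, hindered peroxide anion may substitute slowly, so that base-induced elimination of the mesylate or Kornblum–DeLaMare fragmentation of the propargylic peroxide takes over.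

Fallback: the C6–O bond is made with a small, established peroxide nucleophile and the C3–O bond is made last under acid. It sets out from 16 and 7 and returns at 19.
- 2-Methoxypropene and H2O2 give 2-hydroperoxy-2-methoxypropane F7.
- F7 with CsOH·H2O in DMF displaces the mesylate of 16 with inversion to give tert-butyl{[(3R)-3-[(2-methoxypropan-2-yl)peroxy]pent-4-yn-1-yl]oxy}diphenylsilane F8.
- Lindlar semi-hydrogenation gives tert-butyl{[(3R)-3-[(2-methoxypropan-2-yl)peroxy]pent-4-en-1-yl]oxy}diphenylsilane F9.
- Aqueous acetic acid in THF releases (3R)-5-[(tert-butyldiphenylsilyl)oxy]pent-1-en-3-yl hydroperoxide F10.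
- PPTS-catalysed addition of F10 to allene 7 gives 19.

**Step 11.** Hydrogenolysis of the O–O bond on palladium, or over-reduction of a vinyl group once the alkyne is consumed.

Fallback: from 18 back to 19 by hydrometallation instead of hydrogenation. Cp2Zr(H)Cl (one equivalent, CH2Cl2, 0 °C) adds to the terminal alkyne faster than to the vinyl group or the silyl alkyne and gives chlorobis(cyclopentadienyl){(E)-2-[(R)-peroxy-substituted]vinyl}zirconium F11 (the C-zirconated form of 19). Protonolysis with water gives 19.

**Step 4.** Capture of the allyl cation at the remote carbon, double addition to give a bis-peroxide, or acid-induced decomposition of the tertiary allylic hydroperoxide.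

Fallback: from 7 to 8 through a storable ketal. Methanol with catalytic PPTS adds to 7 to give (6,6-dimethoxyoct-7-en-1-yn-1-yl)tri(propan-2-yl)silane F12. Acid-catalysed exchange of one methoxy group with excess H2O2 under equilibrium control then gives 8.

**Step 14.** Incomplete equilibration, drift to ring-opened material in methanol, or partial loss of the silyl ether.

Fallback: from 21 to 22 through the hemiketal. Mild aqueous acid in THF hydrolyses the ketal to (3R,6S)-6-{2-[(tert-butyldiphenylsilyl)oxy]ethyl}-3-{5-[tri(propan-2-yl)silyl]pent-4-yn-1-yl}-1,2-dioxan-3-ol F13, in which the hydroxyl group takes the axial position. O-Methylation with MeI and Ag2O, with retention at C3, gives 22.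

**Step 18.** Attack of the oxidant on the electron-rich enyne, or β-elimination of the peroxide from aldehyde 28 before it is oxidised further.

Fallback: the oxidation is moved ahead of the coupling; it sets out from 23 and returns at 29. Dess–Martin oxidation gives 2-[(3R,6S)-3-methoxy-3-(pent-4-yn-1-yl)-1,2-dioxan-6-yl]acetaldehyde F14. Oxidation with NaClO2, NaH2PO4 and 2-methylbut-2-ene gives 2-[(3R,6S)-3-methoxy-3-(pent-4-yn-1-yl)-1,2-dioxan-6-yl]acetic acid F15. Sonogashira coupling of F15 with 26 then gives 29.

## Further compounds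

F1 | step 12 | (S)-6-[(tert-butyldiphenylsilyl)oxy]-4-hydroxyhex-2-ynoic acid | OC(=O)C#C[C@@H](O)CCO[Si](c1ccccc1)(c1ccccc1)C(C)(C)C
F2 | step 12 | (R)-5-{2-[(tert-butyldiphenylsilyl)oxy]ethyl}oxolan-2-one | O=C1CC[C@H](CCO[Si](c2ccccc2)(c2ccccc2)C(C)(C)C)O1
F3 | step 12 | {5-[tri(propan-2-yl)silyl]pent-4-yn-1-yl}lithium | [Li]CCCC#C[Si](C(C)C)(C(C)C)C(C)C
F4 | step 12 | (R)-1-[(tert-butyldiphenylsilyl)oxy]-3-hydroxy-11-[tri(propan-2-yl)silyl]undec-10-yn-6-one | CC(C)[Si](C(C)C)(C(C)C)C#CCCCC(=O)CC[C@@H](O)CCO[Si](c1ccccc1)(c1ccccc1)C(C)(C)C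
F5 | step 12 | (R)-1-[(tert-butyldiphenylsilyl)oxy]-6-oxo-11-[tri(propan-2-yl)silyl]undec-10-yn-3-yl methanesulfonate | CC(C)[Si](C(C)C)(C(C)C)C#CCCCC(=O)CC[C@@H](OS(C)(=O)=O)CCO[Si](c1ccccc1)(c1ccccc1)C(C)(C)C
F6 | step 12 | (3R)-1-[(tert-butyldiphenylsilyl)oxy]-6-hydroperoxy-6-methoxy-11-[tri(propan-2-yl)silyl]undec-10-yn-3-yl methanesulfonate | CC(C)[Si](C(C)C)(C(C)C)C#CCCCC(OC)(OO)CC[C@@H](OS(C)(=O)=O)CCO[Si](c1ccccc1)(c1ccccc1)C(C)(C)C
F7 | step 10 | 2-hydroperoxy-2-methoxypropane | COC(C)(C)OO
F8 | step 10 | tert-butyl{[(3R)-3-[(2-methoxypropan-2-yl)peroxy]pent-4-yn-1-yl]oxy}diphenylsilane | COC(C)(C)OO[C@@H](C#C)CCO[Si](c1ccccc1)(c1ccccc1)C(C)(C)C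
F9 | step 10 | tert-butyl{[(3R)-3-[(2-methoxypropan-2-yl)peroxy]pent-4-en-1-yl]oxy}diphenylsilane | COC(C)(C)OO[C@@H](C=C)CCO[Si](c1ccccc1)(c1ccccc1)C(C)(C)C
F10 | step 10 | (3R)-5-[(tert-butyldiphenylsilyl)oxy]pent-1-en-3-yl hydroperoxide | OO[C@@H](C=C)CCO[Si](c1ccccc1)(c1ccccc1)C(C)(C)C
F11 | step 11 | chlorobis(cyclopentadienyl){(E)-2-[(R)-peroxy-substituted]vinyl}zirconium, the C-zirconated form of 19 | CC(C)[Si](C(C)C)(C(C)C)C#CCCCC(OC)(C=C)OO[C@@H](/C=C/[Zr](Cl)(C1C=CC=C1)C1C=CC=C1)CCO[Si](c1ccccc1)(c1ccccc1)C(C)(C)C
F12 | step 4 | (6,6-dimethoxyoct-7-en-1-yn-1-yl)tri(propan-2-yl)silane | COC(OC)(C=C)CCCC#C[Si](C(C)C)(C(C)C)C(C)C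
F13 | step 14 | (3R,6S)-6-{2-[(tert-butyldiphenylsilyl)oxy]ethyl}-3-{5-[tri(propan-2-yl)silyl]pent-4-yn-1-yl}-1,2-dioxan-3-ol | CC(C)[Si](C(C)C)(C(C)C)C#CCCC[C@]1(O)CC[C@@H](CCO[Si](c2ccccc2)(c2ccccc2)C(C)(C)C)OO1
F14 | step 18 | 2-[(3R,6S)-3-methoxy-3-(pent-4-yn-1-yl)-1,2-dioxan-6-yl]acetaldehyde | C#CCCC[C@]1(OC)CC[C@@H](CC=O)OO1
F15 | step 18 | 2-[(3R,6S)-3-methoxy-3-(pent-4-yn-1-yl)-1,2-dioxan-6-yl]acetic acid | C#CCCC[C@]1(OC)CC[C@@H](CC(=O)O)OO1
A1 | alternative 1 | racemic 1-[(E)-hexadec-6-en-4-yn-1-yl]-6-(tert-butyldimethylsilyloxy)-2,3-dioxabicyclo[2.2.2]oct-5-ene | CCCCCCCCC/C=C/C#CCCC[C@@]12CC[C@@H](C=C1O[Si](C)(C)C(C)(C)C)OO2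
A2 | alternative 1 | 1-[(E)-hexadec-6-en-4-yn-1-yl]-2-(tert-butyldimethylsilyloxy)cyclohexa-1,3-diene | CCCCCCCCC/C=C/C#CCCCC1=C(O[Si](C)(C)C(C)(C)C)C=CCC1
A3 | alternative 2 | tert-butyl{2-[(3R,6S)-3-[(E)-hexadec-6-en-4-yn-1-yl]-3-methoxy-1,2-dioxan-6-yl]ethoxy}diphenylsilane | CCCCCCCCC/C=C/C#CCCC[C@]1(OC)CC[C@@H](CCO[Si](c2ccccc2)(c2ccccc2)C(C)(C)C)OO1
A4 | alternative 2 | (3S,12E)-1-[(tert-butyldiphenylsilyl)oxy]-3-hydroperoxy-6,6-dimethoxydocos-12-en-10-yne | CCCCCCCCC/C=C/C#CCCCC(OC)(OC)CC[C@@H](CCO[Si](c1ccccc1)(c1ccccc1)C(C)(C)C)OO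
A5 | alternative 3 | methyl 2-[(3R,6S)-3-methoxy-3-[5-(trimethylsilyl)pent-4-yn-1-yl]-1,2-dioxan-6-yl]acetate | C[Si](C)(C)C#CCCC[C@]1(OC)CC[C@@H](CC(=O)OC)OO1
A6 | alternative 3 | (6-hydroperoxy-6-methoxydec-9-en-1-yn-1-yl)trimethylsilane, racemic | C[Si](C)(C)C#CCCCC(OC)(OO)CCC=C
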